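**Strategy.** Everything rests on cutting the bond between C8 of ring A and the benzylic CH2 of the side chain. A Negishi sp3–sp2 coupling forms it last, joining the complete (2S)-8-bromoflavanone to the complete side chain, used as a β-branched homoallylic alkylzinc iodide, with both preformed stereocentres (C2 and C2'') untouched. The step exploits the position of C8 on ring A: ortho to O7 and O1 and para to the 5-methoxy oxygen, it is brominated selectively and so becomes the coupling site. The precursors are a MOM-protected bromoflavanone, made by asymmetric rhodium-catalysed arylation of a chromone, and a TES-protected (S)-iodide from an Evans alkylation.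

Key step: step 13

Remark 1: the (S)-configured biaryl bisphosphine of step 6 is assumed to direct the aryl group to the chromone face that gives the (2S)-flavanone, as (S)-BINAP-type ligands give (S)-3-arylcyclohexanones; if the sense proved opposite, the (R)-ligand would be used.

Remark 2: side-chain atoms are numbered C1'' (benzylic CH2) to C5''. The spatial arrangement at C2'' is the same from 16 to 23; the descriptor is (S) in 16–21 and (R) in 22 and 23 only because the priority order of the substituents changes.

**Step 1**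
Reactants: 1 5,7-dihydroxy-4H-chromen-4-one
Product: 2 5-hydroxy-7-(methoxymethoxy)-4H-chromen-4-one
Conditions: MOMCl (1.1 equiv), K2CO3, acetone, 0 °C → rt
Reagents that add atoms: chloromethyl methyl ether (MOMCl), COCCl
Why: Williamson-type O-alkylation (MOM protection), in which the acidic, unhindered 7-OH should react alone because the 5-OH is held in a hydrogen bond to the C4 carbonyl.

**Step 2**
Reactants: 2 5-hydroxy-7-(methoxymethoxy)-4H-chromen-4-one
Product: 3 5-methoxy-7-(methoxymethoxy)-4H-chromen-4-one
Conditions: MeI, K2CO3, DMF, 50 °C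
Reagents that add atoms: iodomethane, CI
Why: Williamson ether synthesis on the chelated 5-OH, which needs the warmer DMF conditions but has no competing nucleophilic site left.

**Step 3**
Reactants: 3 5-methoxy-7-(methoxymethoxy)-4H-chromen-4-one
Product: 4 8-bromo-5-methoxy-7-(methoxymethoxy)-4H-chromen-4-one
Conditions: NBS (1.0 equiv), DMF, 0 °C → rt
Reagents that add atoms: N-bromosuccinimide, O=C1CCC(=O)N1Br
Why: Electrophilic aromatic bromination, expected at C8 (ortho to O7 and O1, para to the 5-methoxy oxygen) in preference to C6 (para only to O1, whose lone pair is tied up in the vinylogous ester) and to C3 of the less nucleophilic pyranone ring.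

**Step 4**
Reactants: 5 4-bromobenzene-1,3-diol
Product: 6 1-bromo-2,4-bis(methoxymethoxy)benzene
Conditions: MOMCl (2.5 equiv), K2CO3, acetone, reflux
Reagents that add atoms: chloromethyl methyl ether (MOMCl), COCCl
Why: Double Williamson-type MOM protection of both phenols, giving ethers that tolerate the organolithium, the basic rhodium step and the organozinc coupling.

**Step 5**
Reactants: 6 1-bromo-2,4-bis(methoxymethoxy)benzene
Product: 8 [2,4-bis(methoxymethoxy)phenyl]boronic acid, via aryllithium 7 (not isolated)
Conditions: n-BuLi, THF, −78 °C; B(OiPr)3, −78 °C → rt; aq. HCl to pH 6, 0 °C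
Reagents that add atoms: triisopropyl borate, CC(C)OB(OC(C)C)OC(C)C; water, O
Why: Bromine–lithium exchange followed by borylation of the aryllithium (stabilised by the ortho MOM ether) and hydrolysis of the borate under a near-neutral work-up that the MOM ethers survive.

**Step 6**
Reactants: 4 8-bromo-5-methoxy-7-(methoxymethoxy)-4H-chromen-4-one; 8 [2,4-bis(methoxymethoxy)phenyl]boronic acid
Product: 9 (2S)-2-[2,4-bis(methoxymethoxy)phenyl]-8-bromo-5-methoxy-7-(methoxymethoxy)chroman-4-one
Conditions: [RhCl(C2H4)2]2 (2.5 mol %), (S)-MeO-F12-BIPHEP [(S)-6,6'-dimethoxy-2,2'-bis[bis(3,4,5-trifluorophenyl)phosphino]biphenyl] (6 mol %), KOH (0.2 equiv), 1,4-dioxane/H2O (10:1), 30 °C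
Reagents that add atoms: none
Why: Rhodium-catalysed asymmetric 1,4-addition of an arylboronic acid to an enone (Hayashi–Miyaura reaction) applied to a chromone, in which the aryl-rhodium species inserts the C2=C3 bond on the face selected by the (S)-bisphosphine to set C2 as (S), the electron-poor ligand allowing a temperature low enough for the C8–Br bond and ring C to survive.

**Step 7**
Reactants: 10 (S)-4-benzyl-1,3-oxazolidin-2-one; 11 3-methylbut-2-enoyl chloride
Product: 13 (4S)-4-benzyl-3-(3-methylbut-2-enoyl)-1,3-oxazolidin-2-one, via lithium oxazolidinonide 12 (not isolated)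
Conditions: n-BuLi, THF, −78 °C; then 11, −78 → 0 °C
Reagents that add atoms: none
Why: N-Acylation of the lithiated oxazolidinone with the acid chloride, the standard preparation of an Evans imide.

**Step 8**
Reactants: 13 (4S)-4-benzyl-3-(3-methylbut-2-enoyl)-1,3-oxazolidin-2-one; 14 1-bromo-3-methylbut-2-ene
Product: 16 (4S)-4-benzyl-3-[(2S)-5-methyl-2-(prop-1-en-2-yl)hex-4-enoyl]-1,3-oxazolidin-2-one, via sodium dienolate 15 (not isolated)
Conditions: NaN(SiMe3)2, THF, −78 °C; then 14, −78 → −40 °C
Reagents that add atoms: none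
Why: Evans asymmetric alkylation in its deconjugative form, in which γ-deprotonation gives the chelated (Z)-dienolate that is alkylated at the α-carbon on the face opposite the benzyl group, moving the double bond into the isopropenyl position and setting the α-stereocentre as (S).

**Step 9**
Reactants: 16 (4S)-4-benzyl-3-[(2S)-5-methyl-2-(prop-1-en-2-yl)hex-4-enoyl]-1,3-oxazolidin-2-one
Product: 17 (4S)-4-benzyl-3-{(2S)-2-[(3,3-dimethyloxiran-2-yl)methyl]-3-methylbut-3-enoyl}-1,3-oxazolidin-2-one (mixture of epimers at the oxirane carbon)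
Conditions: mCPBA (1.05 equiv), NaHCO3, CH2Cl2, 0 °C
Reagents that add atoms: 3-chloroperoxybenzoic acid (mCPBA), OOC(=O)c1cccc(Cl)c1
Why: Prilezhaev epoxidation, expected at the electron-rich trisubstituted alkene rather than at the 1,1-disubstituted isopropenyl alkene (also deactivated by the adjacent acyl group); the new oxirane stereocentre is removed in step 10 and is of no consequence.

**Step 10**
Reactants: 17 (4S)-4-benzyl-3-{(2S)-2-[(3,3-dimethyloxiran-2-yl)methyl]-3-methylbut-3-enoyl}-1,3-oxazolidin-2-one
Product: 18 (2S)-5-methyl-2-(prop-1-en-2-yl)hexane-1,5-diol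
Conditions: LiAlH4, THF, 0 °C → rt; aqueous NaOH work-up
Reagents that add atoms: none
Why: Hydride reduction in which LiAlH4 cleaves the imide to the primary alcohol (releasing the auxiliary) and opens the trisubstituted epoxide by SN2 attack at its secondary carbon to give the tertiary alcohol, without touching the stereocentre.

**Step 11**
Reactants: 18 (2S)-5-methyl-2-(prop-1-en-2-yl)hexane-1,5-diol
Product: 19 (5S)-6-iodo-2-methyl-5-(prop-1-en-2-yl)hexan-2-ol
Conditions: I2, PPh3, imidazole, CH2Cl2, 0 °C
Reagents that add atoms: iodine, II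
Why: Appel-type iodination (Garegg–Samuelsson conditions), in which only the primary alcohol forms the alkoxyphosphonium ion and is displaced by iodide, the tertiary alcohol being too hindered.

**Step 12**
Reactants: 19 (5S)-6-iodo-2-methyl-5-(prop-1-en-2-yl)hexan-2-ol
Product: 20 triethyl{[(5S)-6-iodo-2-methyl-5-(prop-1-en-2-yl)hexan-2-yl]oxy}silane
Conditions: Et3SiOTf, 2,6-lutidine, CH2Cl2, −78 → 0 °C
Reagents that add atoms: triethylsilyl trifluoromethanesulfonate, CC[Si](CC)(CC)OS(=O)(=O)C(F)(F)F
Why: Silylation of the hindered tertiary alcohol with a silyl triflate, which removes the acidic proton that would quench the organozinc reagent of step 13 and prevents cyclisation of the iodo alcohol.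

**Step 13**
Reactants: 20 triethyl{[(5S)-6-iodo-2-methyl-5-(prop-1-en-2-yl)hexan-2-yl]oxy}silane; 9 (2S)-2-[2,4-bis(methoxymethoxy)phenyl]-8-bromo-5-methoxy-7-(methoxymethoxy)chroman-4-one
Product: 22 (2S)-2-[2,4-bis(methoxymethoxy)phenyl]-5-methoxy-7-(methoxymethoxy)-8-{(2R)-5-methyl-2-(prop-1-en-2-yl)-5-[(triethylsilyl)oxy]hexyl}chroman-4-one, via alkylzinc iodide 21 (not isolated)
Conditions: Zn dust (activated with BrCH2CH2Br and Me3SiCl), LiCl, THF, 40 °C; then 9, Pd(OAc)2 (5 mol %), SPhos (10 mol %), THF, 25 → 50 °C
Reagents that add atoms: none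
Why: Zinc inserts into the primary C–I bond of 20 (LiCl keeps the organozinc in solution) to give 21, zerovalent palladium ligated by SPhos adds oxidatively to the C8–Br bond of 9, the alkyl group passes from zinc to palladium, and reductive elimination forms the C8–CH2 bond. The closest known reaction type is the Negishi coupling of primary alkylzinc halides with doubly ortho-substituted, electron-rich aryl bromides under dialkylbiarylphosphine ligation. No ring is closed and no stereocentre is created: C2 of ring C and C2'' are carried through, C2'' lying one carbon away from the metal-bearing carbon, so its configuration should be retained. The step needs chemoselectivity for the C–Br bond over the C4 ketone, the acidic C3 methylene and the MOM and TES ethers, which the low basicity and low carbonyl reactivity of an alkylzinc iodide secure, so that ring C is neither enolised nor opened and C2 is not epimerised. It also needs reductive elimination to outrun β-hydride elimination toward the conjugated diene, which the bulky, electron-rich ligand and the primary alkyl group should secure.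

**Step 14**
Reactants: 22 (2S)-2-[2,4-bis(methoxymethoxy)phenyl]-5-methoxy-7-(methoxymethoxy)-8-{(2R)-5-methyl-2-(prop-1-en-2-yl)-5-[(triethylsilyl)oxy]hexyl}chroman-4-one
Product: 23 (2S)-2-(2,4-dihydroxyphenyl)-7-hydroxy-8-[(2R)-5-hydroxy-5-methyl-2-(prop-1-en-2-yl)hexyl]-5-methoxychroman-4-one
Conditions: HCl (ca. 1 M) in MeOH, 0 °C → rt, stopped at full conversion
Reagents that add atoms: none
Why: Acid-catalysed methanolysis of the three aryl MOM acetals and of the tertiary TES ether in one operation, under mild, short conditions meant to leave C2, the isopropenyl group and the tertiary alcohol intact.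

**Compound list**
1 | 5,7-dihydroxy-4H-chromen-4-one | O=c1ccoc2cc(O)cc(O)c12 | starting material
2 | 5-hydroxy-7-(methoxymethoxy)-4H-chromen-4-one | O=c1ccoc2cc(OCOC)cc(O)c12 | intermediate
3 | 5-methoxy-7-(methoxymethoxy)-4H-chromen-4-one | O=c1ccoc2cc(OCOC)cc(OC)c12 | intermediate
4 | 8-bromo-5-methoxy-7-(methoxymethoxy)-4H-chromen-4-one | O=c1ccoc2c(Br)c(OCOC)cc(OC)c12 | intermediate
5 | 4-bromobenzene-1,3-diol | Oc1ccc(Br)c(O)c1 | starting material
6 | 1-bromo-2,4-bis(methoxymethoxy)benzene | COCOc1ccc(Br)c(OCOC)c1 | intermediate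
7 | [2,4-bis(methoxymethoxy)phenyl]lithium | [Li]c1ccc(OCOC)cc1OCOC | intermediate
8 | [2,4-bis(methoxymethoxy)phenyl]boronic acid | OB(O)c1ccc(OCOC)cc1OCOC | intermediate
9 | (2S)-2-[2,4-bis(methoxymethoxy)phenyl]-8-bromo-5-methoxy-7-(methoxymethoxy)chroman-4-one | Brc1c(OCOC)cc(OC)c2c1O[C@H](c1ccc(OCOC)cc1OCOC)CC2=O | intermediate
10 | (S)-4-benzyl-1,3-oxazolidin-2-one | O=C1OC[C@H](Cc2ccccc2)N1 | starting material
11 | 3-methylbut-2-enoyl chloride | CC(C)=CC(=O)Cl | starting material
12 | lithium salt of (S)-4-benzyl-1,3-oxazolidin-2-one | O=C1OC[C@H](Cc2ccccc2)[N-]1.[Li+] | intermediate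
13 | (4S)-4-benzyl-3-(3-methylbut-2-enoyl)-1,3-oxazolidin-2-one | CC(C)=CC(=O)N1[C@@H](Cc2ccccc2)COC1=O | intermediate
14 | 1-bromo-3-methylbut-2-ene | CC(C)=CCBr | starting material
15 | sodium (Z)-dienolate of 13 | C=C(C)/C=C(\[O-])N1[C@@H](Cc2ccccc2)COC1=O.[Na+] | intermediate
16 | (4S)-4-benzyl-3-[(2S)-5-methyl-2-(prop-1-en-2-yl)hex-4-enoyl]-1,3-oxazolidin-2-one | C=C(C)[C@H](CC=C(C)C)C(=O)N1[C@@H](Cc2ccccc2)COC1=O | intermediate
17 | (4S)-4-benzyl-3-{(2S)-2-[(3,3-dimethyloxiran-2-yl)methyl]-3-methylbut-3-enoyl}-1,3-oxazolidin-2-one, both epimers at the oxirane carbon | C=C(C)[C@H](CC1OC1(C)C)C(=O)N1[C@@H](Cc2ccccc2)COC1=O | intermediate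
18 | (2S)-5-methyl-2-(prop-1-en-2-yl)hexane-1,5-diol | C=C(C)[C@H](CCC(C)(C)O)CO | intermediate
19 | (5S)-6-iodo-2-methyl-5-(prop-1-en-2-yl)hexan-2-ol | C=C(C)[C@H](CCC(C)(C)O)CI | intermediate
20 | triethyl{[(5S)-6-iodo-2-methyl-5-(prop-1-en-2-yl)hexan-2-yl]oxy}silane | C=C(C)[C@H](CCC(C)(C)O[Si](CC)(CC)CC)CI | intermediate
21 | {(2S)-5-methyl-2-(prop-1-en-2-yl)-5-[(triethylsilyl)oxy]hexyl}zinc iodide | C=C(C)[C@H](CCC(C)(C)O[Si](CC)(CC)CC)C[Zn]I | intermediate
22 | (2S)-2-[2,4-bis(methoxymethoxy)phenyl]-5-methoxy-7-(methoxymethoxy)-8-{(2R)-5-methyl-2-(prop-1-en-2-yl)-5-[(triethylsilyl)oxy]hexyl}chroman-4-one | C=C(C)[C@H](CCC(C)(C)O[Si](CC)(CC)CC)Cc1c(OCOC)cc(OC)c2c1O[C@H](c1ccc(OCOC)cc1OCOC)CC2=O | intermediate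
23 | (2S)-2-(2,4-dihydroxyphenyl)-7-hydroxy-8-[(2R)-5-hydroxy-5-methyl-2-(prop-1-en-2-yl)hexyl]-5-methoxychroman-4-one (CID44563198) | C=C(C)[C@H](CCC(C)(C)O)Cc1c(O)cc(OC)c2c1O[C@H](c1ccc(O)cc1O)CC2=O | target

**Step count.** Total: 14 steps. Longest linear sequence: 8 steps (steps 7–14, from 10 and 11 to 23).

**Steps most likely to fail**

1. Step 6 (asymmetric 1,4-addition). Insertion of the electron-rich, 5,7-dioxygenated chromone may be slow, so that protodeboronation of the ortho-alkoxy boronic acid takes over, or the facial selectivity may be insufficient. The fallback sets out from 4 and 6 and comes back at 9. Compound 6 is converted with Mg in THF into [2,4-bis(methoxymethoxy)phenyl]magnesium bromide F1, which is added to 4 with catalytic CuBr·SMe2 at −78 °C to give the racemic bromoflavanone F2. A kinetic resolution by Noyori-type asymmetric transfer hydrogenation, RuCl(p-cymene)[(R,R)-TsDPEN] with HCO2H/Et3N, should then reduce the (2R)-enantiomer to the cis-(2R,4R)-flavan-4-ol F3, which is removed by chromatography, and leave 9.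

2. Step 13 (Negishi union). Oxidative addition at the doubly ortho-substituted, electron-rich C8–Br bond may be sluggish, so that protodezincation, or β-hydride elimination from the alkylpalladium intermediate with loss of the C2'' configuration, competes. The fallback sets out from 4 and 21 and comes back at 22. The union is moved one stage earlier: 21 is coupled with the chromone 4 under the same palladium/SPhos catalysis to give the 8-alkylchromone F4, whose aryl bromide is less electron-rich and which carries no enolisable or base-sensitive stereocentre. The rhodium-catalysed asymmetric 1,4-addition of 8 to F4 under the conditions of step 6 then gives 22.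

3. Step 14 (global deprotection). During the acid treatment needed for three MOM ethers, O7–H may add to the isopropenyl group (chroman formation), the tertiary alcohol may ionise, or C2 may epimerise through opening of ring C. The fallback sets out from 9 and comes back at 23. The protecting groups are exchanged before the union, while nothing acid-sensitive is present: HCl in MeOH converts 9 into (2S)-8-bromo-2-(2,4-dihydroxyphenyl)-7-hydroxy-5-methoxychroman-4-one F5, and TBSCl with imidazole in DMF gives its tris(tert-butyldimethylsilyl) ether F6. Negishi coupling of F6 with 21 as in step 13 gives the fully silylated coupled flavanone F7, and HF·pyridine buffered with pyridine in THF at 0 °C removes all four silyl groups to give 23.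

**Further compounds**
F1 | step 6 | [2,4-bis(methoxymethoxy)phenyl]magnesium bromide | COCOc1ccc([Mg]Br)c(OCOC)c1
F2 | step 6 | racemic 2-[2,4-bis(methoxymethoxy)phenyl]-8-bromo-5-methoxy-7-(methoxymethoxy)chroman-4-one | Brc1c(OCOC)cc(OC)c2c1OC(c1ccc(OCOC)cc1OCOC)CC2=O
F3 | step 6 | (2R,4R)-2-[2,4-bis(methoxymethoxy)phenyl]-8-bromo-5-methoxy-7-(methoxymethoxy)chroman-4-ol | Brc1c(OCOC)cc(OC)c2c1O[C@@H](c1ccc(OCOC)cc1OCOC)C[C@H]2O
F4 | step 13 | 5-methoxy-7-(methoxymethoxy)-8-{(2R)-5-methyl-2-(prop-1-en-2-yl)-5-[(triethylsilyl)oxy]hexyl}-4H-chromen-4-one | C=C(C)[C@H](CCC(C)(C)O[Si](CC)(CC)CC)Cc1c(OCOC)cc(OC)c2c(=O)ccoc12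
F5 | step 14 | (2S)-8-bromo-2-(2,4-dihydroxyphenyl)-7-hydroxy-5-methoxychroman-4-one | Brc1c(O)cc(OC)c2c1O[C@H](c1ccc(O)cc1O)CC2=O
F6 | step 14 | (2S)-8-bromo-2-{2,4-bis[(tert-butyldimethylsilyl)oxy]phenyl}-7-[(tert-butyldimethylsilyl)oxy]-5-methoxychroman-4-one | Brc1c(O[Si](C)(C)C(C)(C)C)cc(OC)c2c1O[C@H](c1ccc(O[Si](C)(C)C(C)(C)C)cc1O[Si](C)(C)C(C)(C)C)CC2=O
F7 | step 14 | (2S)-2-{2,4-bis[(tert-butyldimethylsilyl)oxy]phenyl}-7-[(tert-butyldimethylsilyl)oxy]-5-methoxy-8-{(2R)-5-methyl-2-(prop-1-en-2-yl)-5-[(triethylsilyl)oxy]hexyl}chroman-4-one | C=C(C)[C@H](CCC(C)(C)O[Si](CC)(CC)CC)Cc1c(O[Si](C)(C)C(C)(C)C)cc(OC)c2c1O[C@H](c1ccc(O[Si](C)(C)C(C)(C)C)cc1O[Si](C)(C)C(C)(C)C)CC2=O
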